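Start from the constants: substrate has two exits, through partner and through second reagent, and the three flasks differ in what each exit sees.

    substrate + partner → intermediate (k1 = 0.0021 /M/s)
    second reagent + intermediate → target (k2 = 0.024 /M/s)
    substrate + second reagent → side product (k3 = 0.0034 /M/s)
    second reagent ⇌ dormant form (K4 = 0.24, k4 = 7.5 × 10⁻⁵ /s)
    target → over-reaction product (k5 = 3.5 × 10⁻⁶ /s)
    crystals ⇌ target, rate k6*(cs6 - [target]) while solid is left; crystals form when [target] > cs6 (cs6 = 9.6 mM, k6 = 0.0053 /s)

in all of them: second reagent 35.0 mM; time 8.0 h
- Monday's: substrate 14 mM (fed, over 6.0 h); partner 25.2 mM; all else is in the flask from the start; the feed brings no volume worth counting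
- Saturday's: substrate 14 mM; partner 25.2 mM; everything together at the start
- Wednesday's: substrate 14 mM; partner 25.2 mM (fed, over 6.0 h); all else is in the flask from the start; the feed brings no volume worth counting

- for target the crystals are counted in
- as a solid, counted per litre of solution: crystals
- run time (Monday's): 8.0 h

- the flask that comes out highest in amount of target, in percent of the substrate charged, or "all alike" when all lie within 1.5 percentage points (Monday's / Saturday's / Wednesday's / all alike)
- target at the end, in percent of the substrate charged, Monday's
- target at the end, in percent of the substrate charged, Saturday's
- target at the end, in percent of the substrate charged, Wednesday's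

Freeze one level for a first reckoning. On Wednesday's the exchange with the dormant form relaxes with a half-life of 0.497 h, shorter than the 1.6 h that substrate has against second reagent on Saturday's. So you split second reagent between free and dormant by 0.24, which puts free second reagent at its charge over one plus 0.24, or 28.2 mM. Each substrate spent takes one second reagent by either exit in the end, so up to 14 mM of the 35.0 mM can go, and holding free second reagent at that level is a rough choice of yours, not a property of the flask. The side exit then runs at s = 0.345 /h, and partner as charged gives u = 0.191 /h. Your useful share is φ = u/(u+s), the fraction of spent substrate that leaves through partner (the selectivity). With full partner it is 35.5%. Over-reaction is slow, since Saturday's half-life of 55 h exceeds the 8.0 h run, so you count target as φ times substrate spent.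

For Saturday's that gives 35.0%. On this reckoning Monday's substrate has a lifetime of 1.87 h and keeps 10.2% unspent, which gives 31.9%.

On Wednesday's partner climbs with time, so substrate meets the partner present at its own lifetime τ, taken self-consistently: τ = 2.38 h. That partner is 9.98 mM, and Wednesday's useful share φ is 17.9%.

The forecast gave 30%, 33% and 17.5% for Monday's, Saturday's and Wednesday's, with Saturday's highest, holding that “feeding the partner starves the useful path early”.

The flasks give 28.8%, 32.6% and 15.9%, with Saturday's highest.

Wednesday's ends with side product at 77.3%, against 60.9% on Saturday's. Its target, over-reaction product and intermediate together are 18.4% of substrate spent, beside φ of 17.9%. Now charge Wednesday's with 100 mM of partner, still fed. τ becomes 1.76 h, the partner met 29.4 mM, and φ 39.1%. That flask ends with target at 36.2% and over-reaction product at 2.19%.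

The numbers of this flask are those of an exercise; the result is computed.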